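**Retrosynthetic overview**

1. Ring C is formed last: the isoflavone is cut back to chalcone epoxide 23 (1,2-acyl shift to the 2-aryl-3-oxopropanal 24, then O1–C2 closure and loss of water), and the chalcone is cut at its Cα=Cβ bond into ring A acetophenone 21 and ring B aldehyde 17.
2. Ring B is built, not bought: its contiguous edge C1' (carbon), C2' (OMe), C3' (prenyl), C4' (OH) is read as C5, C4 and C3 of 2-pyranone 7 plus the oxygen-bearing carbon of ynol ether 11. The disconnection is C3'–C4' and C5'–C6' ([4+2] cycloaddition, then loss of CO2).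
3. Pyranone 7 comes from dimethyl 3-oxopentanedioate and trimethyl orthoformate (pyranone ring), prenylation at C3 (the carbon between the two oxygenated carbons) and O-methylation.
4. Ring A comes from 2,4,6-trihydroxyacetophenone by twofold C-prenylation at its two free ring carbons; its mirror symmetry makes the two ortho oxygens equivalent for ring C closure.
5. Order of ring formation: pyranone ring (step 1), ring B (step 5), ring C (step 15); ring A is purchased.

Key step: step 5

Remark on the chemistry: the target has no stereocentre; the stereocentres that appear on the way (bridged lactone 12, epoxide 23, keto-aldehyde 24, hemiacetal 26) are racemic and are all destroyed before the end.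

**Route**

Step 1
Reactants: 1 dimethyl 3-oxopentanedioate; 2 trimethyl orthoformate
Product: 4 methyl 4-hydroxy-2-oxo-2H-pyran-5-carboxylate, via methoxymethylidene diester 3 (not isolated)
Conditions: Ac2O, 130 °C; evaporate; then 1 M aq HCl, 0 °C to rt
Reagents that add atoms: water, O
Why: Orthoester condensation at one activated methylene gives the alkoxymethylidene 1,3-dicarbonyl compound 3, whose enol ether is hydrolysed by aqueous acid to the hydroxymethylidene enol; this lactonises onto the distal ester (six-ring closure with loss of methanol) to the 4-hydroxy-2-pyranone, a known pyranone synthesis from 3-oxoglutarates.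

Step 2
Reactants: 4 methyl 4-hydroxy-2-oxo-2H-pyran-5-carboxylate; 5 3-methylbut-2-enyl acetate
Product: 6 methyl 4-hydroxy-3-(3-methylbut-2-enyl)-2-oxo-2H-pyran-5-carboxylate
Conditions: Pd(PPh3)4 (5 mol %), DBU (1 equiv), PhMe, 60 °C; dilute citric acid work-up
Reagents that add atoms: none
Why: Tsuji–Trost allylation: the zerovalent palladium catalyst ionises prenyl acetate to the 1,1-dimethylallyl complex, which the soft anion of the 4-hydroxy-2-pyranone should attack through C3 at the unhindered CH2 terminus, and any O-prenyl ether re-ionises under the catalyst so that the C3-prenyl compound accumulates.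

Step 3
Reactants: 6 methyl 4-hydroxy-3-(3-methylbut-2-enyl)-2-oxo-2H-pyran-5-carboxylate
Product: 7 methyl 4-methoxy-3-(3-methylbut-2-enyl)-2-oxo-2H-pyran-5-carboxylate
Conditions: Me2SO4, K2CO3, acetone, reflux
Reagents that add atoms: dimethyl sulfate, COS(=O)(=O)OC
Why: O-alkylation of the vinylogous acid with a hard methylating agent should give the 4-methoxy-2-pyranone, the usual outcome for 4-hydroxy-2-pyranones under these conditions.

Step 4
Reactants: 8 ethyne
Product: 11 (ethynyloxy)triisopropylsilane, via lithium acetylide 9 (not isolated), via lithium ethynolate 10 (not isolated)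
Conditions: n-BuLi, THF, −78 °C; t-BuOOLi (from t-BuOOH and LiN(SiMe3)2), THF, −78 to 0 °C; i-Pr3SiOSO2CF3, −78 °C to rt; pentane extraction, distillation
Reagents that add atoms: tert-butyl hydroperoxide, CC(C)(C)OO; triisopropylsilyl trifluoromethanesulfonate, CC(C)[Si](C(C)C)(C(C)C)OS(=O)(=O)C(F)(F)F
Why: Electrophilic oxygenation of a lithium acetylide by the lithium alkyl peroxide (an oxenoid) gives the lithium ynolate, and the bulky silyl triflate silylates it at oxygen, which is the known way from terminal alkynes to silyl ynol ethers.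

Step 5
Reactants: 7 methyl 4-methoxy-3-(3-methylbut-2-enyl)-2-oxo-2H-pyran-5-carboxylate; 11 (ethynyloxy)triisopropylsilane
Product: 13 methyl 2-methoxy-3-(3-methylbut-2-enyl)-4-(triisopropylsilyloxy)benzoate, via bridged lactone 12 (not isolated)
Conditions: 11 (3 equiv), PhMe, 110 °C, sealed tube
Reagents that add atoms: none
Why: This is the inverse-electron-demand Diels–Alder reaction of a 2-pyranone-5-carboxylate with an electron-rich alkyne followed by retro-[4+2] loss of CO2, a known way from pyranones to benzoates: the nucleophilic terminal CH of 11 adds to C6 of 7 (beta to the C5 ester and vinylogous to the lactone carbonyl) and the oxygen-bearing carbon bonds to C3, in a concerted but strongly asynchronous (at the limit zwitterionic) [4+2] across C3 and C6. Ring B is closed by this intermolecular cycloaddition, which makes C5'–C6' and C3'–C4' in one operation and gives the 2-oxabicyclo[2.2.2]octadienone 12; at the reaction temperature 12 should expel CO2 by cycloreversion, driven by formation of the benzene ring. The two bridgehead stereocentres of 12 are transient and vanish in the cycloreversion, so no stereocontrol is needed. The step needs regioselectivity (OSi carbon to C3, not to C6) and chemoselectivity (ynol ether, not a prenyl alkene, as dienophile): the first is secured by the matched polarisation of both partners, the ester making C6 the electrophilic terminus and the 4-OMe group making C3 the nucleophilic one, and the second by the inertness of an unactivated trisubstituted alkene towards an electron-poor diene. The product should carry ester, OMe, prenyl and OSi on four neighbouring carbons in the order fixed by the pyranone, with no positional isomer to separate.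

Step 6
Reactants: 13 methyl 2-methoxy-3-(3-methylbut-2-enyl)-4-(triisopropylsilyloxy)benzoate
Product: 14 methyl 4-hydroxy-2-methoxy-3-(3-methylbut-2-enyl)benzoate
Conditions: Bu4NF, AcOH, THF, 0 °C
Reagents that add atoms: none
Why: Fluoride cleavage of an aryl silyl ether; the silyl group is exchanged here because an aryl silyl ether para to a carbonyl group would not survive the hydroxide of steps 12 and 13.

Step 7
Reactants: 14 methyl 4-hydroxy-2-methoxy-3-(3-methylbut-2-enyl)benzoate
Product: 15 methyl 2-methoxy-4-(methoxymethoxy)-3-(3-methylbut-2-enyl)benzoate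
Conditions: MOMCl, i-Pr2NEt, CH2Cl2, 0 °C to rt
Reagents that add atoms: chloromethyl methyl ether, COCCl
Why: O-alkylation of the phenol to its methoxymethyl acetal, which is stable to hydride, hydroxide and alkaline peroxide and is removed together with the ring A acetals in the last step.

Step 8
Reactants: 15 methyl 2-methoxy-4-(methoxymethoxy)-3-(3-methylbut-2-enyl)benzoate
Product: 16 [2-methoxy-4-(methoxymethoxy)-3-(3-methylbut-2-enyl)phenyl]methanol
Conditions: i-Bu2AlH (2.5 equiv), CH2Cl2, −78 to 0 °C
Reagents that add atoms: none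
Why: Hydride reduction of the benzoate to the benzylic alcohol; acetal, aryl ether and prenyl alkene are inert to the aluminium hydride at this temperature.

Step 9
Reactants: 16 [2-methoxy-4-(methoxymethoxy)-3-(3-methylbut-2-enyl)phenyl]methanol
Product: 17 2-methoxy-4-(methoxymethoxy)-3-(3-methylbut-2-enyl)benzaldehyde
Conditions: MnO2, CH2Cl2, rt
Reagents that add atoms: none
Why: Selective oxidation of a benzylic alcohol to the aldehyde by MnO2, which should not touch the allylic C–H bonds of the prenyl group or over-oxidise.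

Step 10
Reactants: 18 1-(2,4,6-trihydroxyphenyl)ethanone; 19 1-bromo-3-methylbut-2-ene
Product: 20 1-[2,4,6-trihydroxy-3,5-bis(3-methylbut-2-enyl)phenyl]ethanone
Conditions: 19 (2.1 equiv), 10 % aq KOH, 0 °C to rt
Reagents that add atoms: none
Why: C-alkylation of the acylphloroglucinol polyphenolate in water (the oxygens are solvated, the soft allylic bromide attacks carbon) at its only two free ring carbons, the known direct diprenylation of phloroacetophenone; the mono- and over-alkylated by-products would be removed by chromatography.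

Step 11
Reactants: 20 1-[2,4,6-trihydroxy-3,5-bis(3-methylbut-2-enyl)phenyl]ethanone
Product: 21 1-[2,4,6-tris(methoxymethoxy)-3,5-bis(3-methylbut-2-enyl)phenyl]ethanone
Conditions: NaH (3.5 equiv), MOMCl (3.5 equiv), DMF, 0 °C to rt
Reagents that add atoms: chloromethyl methyl ether, COCCl
Why: Exhaustive O-alkylation of the phenolates (the hard chloromethyl ether reacts at oxygen, the strong base also opens the hydrogen-bonded ortho phenols), needed because a free ortho phenol would divert the alkaline epoxidation of step 13 into flavonol or aurone formation.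

Step 12
Reactants: 21 1-[2,4,6-tris(methoxymethoxy)-3,5-bis(3-methylbut-2-enyl)phenyl]ethanone; 17 2-methoxy-4-(methoxymethoxy)-3-(3-methylbut-2-enyl)benzaldehyde
Product: 22 (E)-3-[2-methoxy-4-(methoxymethoxy)-3-(3-methylbut-2-enyl)phenyl]-1-[2,4,6-tris(methoxymethoxy)-3,5-bis(3-methylbut-2-enyl)phenyl]prop-2-en-1-one
Conditions: KOH, EtOH/H2O, rt
Reagents that add atoms: none
Why: Claisen–Schmidt condensation of the methyl ketone enolate with the non-enolisable aldehyde, with dehydration of the aldol under the conditions to the conjugated E-enone, standard for MOM-protected prenylated chalcones.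

Step 13
Reactants: 22 (E)-chalcone
Product: 23 trans-{3-[2-methoxy-4-(methoxymethoxy)-3-(3-methylbut-2-enyl)phenyl]oxiran-2-yl}[2,4,6-tris(methoxymethoxy)-3,5-bis(3-methylbut-2-enyl)phenyl]methanone (racemic)
Conditions: 30 % H2O2, NaOH, MeOH/THF, 0 °C to rt
Reagents that add atoms: hydrogen peroxide, OO
Why: Weitz–Scheffer nucleophilic epoxidation, in which hydroperoxide adds only to the electron-poor enone and leaves the three prenyl alkenes alone; the trans relative configuration of the two new stereocentres follows from the E-alkene and ring closure of the intermediate enolate in its less hindered rotamer, and both centres are racemic and erased in steps 14 and 15.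

Step 14
Reactants: 23 trans-chalcone epoxide (racemic)
Product: 24 2-[2-methoxy-4-(methoxymethoxy)-3-(3-methylbut-2-enyl)phenyl]-3-oxo-3-[2,4,6-tris(methoxymethoxy)-3,5-bis(3-methylbut-2-enyl)phenyl]propanal (racemic)
Conditions: BF3·OEt2 (1.1 equiv), CH2Cl2, −78 to −20 °C, short time; Et3N quench
Reagents that add atoms: none
Why: Meinwald-type rearrangement of a chalcone epoxide: the Lewis acid opens the C–O bond at the benzylic carbon (cation stabilised by the 2-OMe/4-OMOM aryl ring) and the aroyl group shifts 1,2 to that carbon, leaving the aldehyde, a known entry to 2-aryl-3-oxopropanals; the very labile benzylic C–O bond should allow a temperature at which the acetals and prenyl groups survive, and the new stereocentre is racemic, enolisable and lost in step 15.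

Step 15
Reactants: 24 2-aryl-3-oxopropanal (racemic)
Product: 27 5,7-dihydroxy-3-[4-hydroxy-2-methoxy-3-(3-methylbut-2-enyl)phenyl]-6,8-bis(3-methylbut-2-enyl)chromen-4-one, via tetraphenol keto-aldehyde 25 (not isolated), via 2-hydroxyisoflavanone 26 (not isolated)
Conditions: 3 M aq HCl, MeOH, 45 °C
Reagents that add atoms: none
Why: Acid-catalysed acetal exchange with methanol removes the four MOM groups, a freed ortho phenol of ring A adds to the aldehyde (six-ring hemiacetal, the two ortho oxygens being equivalent by symmetry) and dehydration gives the chromen-4-one, the standard closure of 2-aryl-3-oxopropanals to isoflavones under conditions commonly used to unmask prenylated flavonoids.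

**Compound list**

1 | dimethyl 3-oxopentanedioate | COC(=O)CC(=O)CC(=O)OC | starting material
2 | trimethyl orthoformate | COC(OC)OC | starting material
3 | dimethyl 2-(methoxymethylidene)-3-oxopentanedioate (not isolated) | COC=C(C(=O)OC)C(=O)CC(=O)OC | intermediate
4 | methyl 4-hydroxy-2-oxo-2H-pyran-5-carboxylate | COC(=O)c1coc(=O)cc1O | intermediate
5 | 3-methylbut-2-enyl acetate (prenyl acetate) | CC(=O)OCC=C(C)C | starting material
6 | methyl 4-hydroxy-3-(3-methylbut-2-enyl)-2-oxo-2H-pyran-5-carboxylate | COC(=O)c1coc(=O)c(CC=C(C)C)c1O | intermediate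
7 | methyl 4-methoxy-3-(3-methylbut-2-enyl)-2-oxo-2H-pyran-5-carboxylate | COC(=O)c1coc(=O)c(CC=C(C)C)c1OC | intermediate
8 | ethyne | C#C | starting material
9 | lithium acetylide (not isolated) | [Li]C#C | intermediate
10 | lithium ethynolate (not isolated) | [Li]OC#C | intermediate
11 | (ethynyloxy)triisopropylsilane | C#CO[Si](C(C)C)(C(C)C)C(C)C | intermediate
12 | methyl 5-methoxy-4-(3-methylbut-2-enyl)-3-oxo-8-(triisopropylsilyloxy)-2-oxabicyclo[2.2.2]octa-5,7-diene-6-carboxylate (racemic, bridgeheads fixed by the bicycle, not isolated) | COC(=O)C1=C(OC)C2(CC=C(C)C)C(=O)OC1C=C2O[Si](C(C)C)(C(C)C)C(C)C | intermediate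
13 | methyl 2-methoxy-3-(3-methylbut-2-enyl)-4-(triisopropylsilyloxy)benzoate | COC(=O)c1ccc(O[Si](C(C)C)(C(C)C)C(C)C)c(CC=C(C)C)c1OC | intermediate
14 | methyl 4-hydroxy-2-methoxy-3-(3-methylbut-2-enyl)benzoate | COC(=O)c1ccc(O)c(CC=C(C)C)c1OC | intermediate
15 | methyl 2-methoxy-4-(methoxymethoxy)-3-(3-methylbut-2-enyl)benzoate | COCOc1ccc(C(=O)OC)c(OC)c1CC=C(C)C | intermediate
16 | [2-methoxy-4-(methoxymethoxy)-3-(3-methylbut-2-enyl)phenyl]methanol | COCOc1ccc(CO)c(OC)c1CC=C(C)C | intermediate
17 | 2-methoxy-4-(methoxymethoxy)-3-(3-methylbut-2-enyl)benzaldehyde | COCOc1ccc(C=O)c(OC)c1CC=C(C)C | intermediate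
18 | 1-(2,4,6-trihydroxyphenyl)ethanone | CC(=O)c1c(O)cc(O)cc1O | starting material
19 | 1-bromo-3-methylbut-2-ene (prenyl bromide) | CC(C)=CCBr | starting material
20 | 1-[2,4,6-trihydroxy-3,5-bis(3-methylbut-2-enyl)phenyl]ethanone | CC(=O)c1c(O)c(CC=C(C)C)c(O)c(CC=C(C)C)c1O | intermediate
21 | 1-[2,4,6-tris(methoxymethoxy)-3,5-bis(3-methylbut-2-enyl)phenyl]ethanone | CC(=O)c1c(OCOC)c(CC=C(C)C)c(OCOC)c(CC=C(C)C)c1OCOC | intermediate
22 | (E)-3-[2-methoxy-4-(methoxymethoxy)-3-(3-methylbut-2-enyl)phenyl]-1-[2,4,6-tris(methoxymethoxy)-3,5-bis(3-methylbut-2-enyl)phenyl]prop-2-en-1-one | COCOc1ccc(/C=C/C(=O)c2c(OCOC)c(CC=C(C)C)c(OCOC)c(CC=C(C)C)c2OCOC)c(OC)c1CC=C(C)C | intermediate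
23 | trans-{3-[2-methoxy-4-(methoxymethoxy)-3-(3-methylbut-2-enyl)phenyl]oxiran-2-yl}[2,4,6-tris(methoxymethoxy)-3,5-bis(3-methylbut-2-enyl)phenyl]methanone (racemic; one enantiomer drawn) | O=C(c1c(OCOC)c(CC=C(C)C)c(OCOC)c(CC=C(C)C)c1OCOC)[C@@H]2O[C@H]2c3ccc(OCOC)c(CC=C(C)C)c3OC | intermediate
24 | 2-[2-methoxy-4-(methoxymethoxy)-3-(3-methylbut-2-enyl)phenyl]-3-oxo-3-[2,4,6-tris(methoxymethoxy)-3,5-bis(3-methylbut-2-enyl)phenyl]propanal (racemic) | O=CC(c1ccc(OCOC)c(CC=C(C)C)c1OC)C(=O)c2c(OCOC)c(CC=C(C)C)c(OCOC)c(CC=C(C)C)c2OCOC | intermediate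
25 | 2-[4-hydroxy-2-methoxy-3-(3-methylbut-2-enyl)phenyl]-3-oxo-3-[2,4,6-trihydroxy-3,5-bis(3-methylbut-2-enyl)phenyl]propanal (racemic, not isolated) | O=CC(c1ccc(O)c(CC=C(C)C)c1OC)C(=O)c2c(O)c(CC=C(C)C)c(O)c(CC=C(C)C)c2O | intermediate
26 | 2,5,7-trihydroxy-3-[4-hydroxy-2-methoxy-3-(3-methylbut-2-enyl)phenyl]-6,8-bis(3-methylbut-2-enyl)-2,3-dihydrochromen-4-one (racemic mixture of diastereomers, not isolated) | OC1Oc2c(CC=C(C)C)c(O)c(CC=C(C)C)c(O)c2C(=O)C1c3ccc(O)c(CC=C(C)C)c3OC | intermediate
27 | 5,7-dihydroxy-3-[4-hydroxy-2-methoxy-3-(3-methylbut-2-enyl)phenyl]-6,8-bis(3-methylbut-2-enyl)chromen-4-one | COc1c(-c2coc3c(CC=C(C)C)c(O)c(CC=C(C)C)c(O)c3c2=O)ccc(O)c1CC=C(C)C | target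

**Count and risks**

Total step count: 15.
Longest linear sequence: 12 steps (steps 1, 2, 3, 5, 6, 7, 8, 9, 12, 13, 14, 15); steps 4, 10 and 11 are side branches.

Steps most likely to fail:

1. Step 5. The first bond (alkyne CH to C6) may form while closure onto the prenyl-bearing C3, flanked by OMe and the incoming OSi carbon, is slow, so that the dipolar intermediate diverts (silyl transfer, four-ring adduct), or the ynol ether is used up by thermal isomerisation to a silylketene and oligomerisation before it adds. The 4-OMe group also lowers the electron demand of the diene. The fallback takes ring B from an existing benzene ring by directed metalation, all known chemistry. It sets out from prenyl bromide 19 and returns to the route at aldehyde 17, replacing steps 1 to 9. Commercial 1,3-bis(methoxymethoxy)benzene F1 is lithiated between its two acetal oxygens (n-BuLi, THF, 0 °C) to 2-lithio-1,3-bis(methoxymethoxy)benzene F2, which with CuI (catalytic) and 19 gives 1,3-bis(methoxymethoxy)-2-(3-methylbut-2-enyl)benzene F3. A second ortho-lithiation (n-BuLi, TMEDA, THF, 0 °C) gives 4-lithio-1,3-bis(methoxymethoxy)-2-(3-methylbut-2-enyl)benzene F4, which is quenched with DMF to 2,4-bis(methoxymethoxy)-3-(3-methylbut-2-enyl)benzaldehyde F5. The acetal next to the formyl group, activated by the neighbouring carbonyl, is removed selectively (catalytic I2 in MeOH, rt) to give 2-hydroxy-4-(methoxymethoxy)-3-(3-methylbut-2-enyl)benzaldehyde F6, and MeI/K2CO3 in DMF gives 17.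

2. Step 14. The benzylic cation may be captured by the neighbouring acetal oxygen of ring A (loss of that MOM group and dihydroflavonol-type closure), hydride may shift in place of the hindered aroyl group, or a phenol freed by the Lewis acid may add to its ortho prenyl group. The fallback reaches the same carbon skeleton through a deoxybenzoin and an enaminone without any acyl shift. It sets out from benzylic alcohol 16 and prenyl bromide 19 and returns at target 27. Alcohol 16 is converted (MsCl, Et3N, LiCl, THF) into 1-(chloromethyl)-2-methoxy-4-(methoxymethoxy)-3-(3-methylbut-2-enyl)benzene F7 and this, with Mg in THF at 0 °C, into [2-methoxy-4-(methoxymethoxy)-3-(3-methylbut-2-enyl)benzyl]magnesium chloride F8. Separately, commercial 2,4,6-trihydroxybenzaldehyde F9 is diprenylated with 19 as in step 10 to 2,4,6-trihydroxy-3,5-bis(3-methylbut-2-enyl)benzaldehyde F10 and protected as in step 11 to 2,4,6-tris(methoxymethoxy)-3,5-bis(3-methylbut-2-enyl)benzaldehyde F11. Addition of F8 to F11 gives the racemic carbinol 2-[2-methoxy-4-(methoxymethoxy)-3-(3-methylbut-2-enyl)phenyl]-1-[2,4,6-tris(methoxymethoxy)-3,5-bis(3-methylbut-2-enyl)phenyl]ethanol F12, and Dess–Martin periodinane oxidises it to the deoxybenzoin 2-[2-methoxy-4-(methoxymethoxy)-3-(3-methylbut-2-enyl)phenyl]-1-[2,4,6-tris(methoxymethoxy)-3,5-bis(3-methylbut-2-enyl)phenyl]ethanone F13. Heating with N,N-dimethylformamide dimethyl acetal (PhMe, 90 °C) gives the enaminone 3-(dimethylamino)-2-[2-methoxy-4-(methoxymethoxy)-3-(3-methylbut-2-enyl)phenyl]-1-[2,4,6-tris(methoxymethoxy)-3,5-bis(3-methylbut-2-enyl)phenyl]prop-2-en-1-one F14. Under the acid conditions of step 15, F14 loses its acetals and closes ring C by displacement of dimethylamine, giving 27.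

3. Step 4. The ynolate may be over-oxidised by the peroxide, silylation may go to carbon (silylketene), and the acid-sensitive, fairly volatile ynol ether may be lost on isolation. The fallback replaces the alkyne by a ketene bis(silyl) acetal, which reaches the same oxidation level by eliminating silanol after the cycloaddition; cycloadditions of 2-pyranone-5-carboxylates with ketene acetals to para-oxygenated benzoates are known. It sets out from pyranone 7 and returns at phenol 14, replacing steps 4 to 6. Commercial trimethylsilyl acetate F15 is converted (LiN(i-Pr)2, THF, −78 °C; Me3SiCl) into 1,1-bis(trimethylsilyloxy)ethene F16. Heating F16 with 7 in PhMe should give the bridged adduct methyl 5-methoxy-4-(3-methylbut-2-enyl)-3-oxo-8,8-bis(trimethylsilyloxy)-2-oxabicyclo[2.2.2]oct-5-ene-6-carboxylate F17. This loses CO2 to the diene methyl 2-methoxy-3-(3-methylbut-2-enyl)-4,4-bis(trimethylsilyloxy)cyclohexa-1,5-diene-1-carboxylate F18, which aromatises by loss of silanol to methyl 2-methoxy-3-(3-methylbut-2-enyl)-4-(trimethylsilyloxy)benzoate F19. K2CO3 in MeOH cleaves F19 to 14.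

**Further compounds**

F1 | step 5 | 1,3-bis(methoxymethoxy)benzene | COCOc1cccc(OCOC)c1
F2 | step 5 | 2-lithio-1,3-bis(methoxymethoxy)benzene | [Li]c1c(OCOC)cccc1OCOC
F3 | step 5 | 1,3-bis(methoxymethoxy)-2-(3-methylbut-2-enyl)benzene | COCOc1cccc(OCOC)c1CC=C(C)C
F4 | step 5 | 4-lithio-1,3-bis(methoxymethoxy)-2-(3-methylbut-2-enyl)benzene | [Li]c1ccc(OCOC)c(CC=C(C)C)c1OCOC
F5 | step 5 | 2,4-bis(methoxymethoxy)-3-(3-methylbut-2-enyl)benzaldehyde | COCOc1ccc(C=O)c(OCOC)c1CC=C(C)C
F6 | step 5 | 2-hydroxy-4-(methoxymethoxy)-3-(3-methylbut-2-enyl)benzaldehyde | COCOc1ccc(C=O)c(O)c1CC=C(C)C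
F7 | step 14 | 1-(chloromethyl)-2-methoxy-4-(methoxymethoxy)-3-(3-methylbut-2-enyl)benzene | COCOc1ccc(CCl)c(OC)c1CC=C(C)C
F8 | step 14 | [2-methoxy-4-(methoxymethoxy)-3-(3-methylbut-2-enyl)benzyl]magnesium chloride | COCOc1ccc(C[Mg]Cl)c(OC)c1CC=C(C)C
F9 | step 14 | 2,4,6-trihydroxybenzaldehyde | O=Cc1c(O)cc(O)cc1O
F10 | step 14 | 2,4,6-trihydroxy-3,5-bis(3-methylbut-2-enyl)benzaldehyde | O=Cc1c(O)c(CC=C(C)C)c(O)c(CC=C(C)C)c1O
F11 | step 14 | 2,4,6-tris(methoxymethoxy)-3,5-bis(3-methylbut-2-enyl)benzaldehyde | O=Cc1c(OCOC)c(CC=C(C)C)c(OCOC)c(CC=C(C)C)c1OCOC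
F12 | step 14 | 2-[2-methoxy-4-(methoxymethoxy)-3-(3-methylbut-2-enyl)phenyl]-1-[2,4,6-tris(methoxymethoxy)-3,5-bis(3-methylbut-2-enyl)phenyl]ethanol (racemic) | OC(Cc1ccc(OCOC)c(CC=C(C)C)c1OC)c2c(OCOC)c(CC=C(C)C)c(OCOC)c(CC=C(C)C)c2OCOC
F13 | step 14 | 2-[2-methoxy-4-(methoxymethoxy)-3-(3-methylbut-2-enyl)phenyl]-1-[2,4,6-tris(methoxymethoxy)-3,5-bis(3-methylbut-2-enyl)phenyl]ethanone | O=C(Cc1ccc(OCOC)c(CC=C(C)C)c1OC)c2c(OCOC)c(CC=C(C)C)c(OCOC)c(CC=C(C)C)c2OCOC
F14 | step 14 | 3-(dimethylamino)-2-[2-methoxy-4-(methoxymethoxy)-3-(3-methylbut-2-enyl)phenyl]-1-[2,4,6-tris(methoxymethoxy)-3,5-bis(3-methylbut-2-enyl)phenyl]prop-2-en-1-one | CN(C)C=C(c1ccc(OCOC)c(CC=C(C)C)c1OC)C(=O)c2c(OCOC)c(CC=C(C)C)c(OCOC)c(CC=C(C)C)c2OCOC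
F15 | step 4 | trimethylsilyl acetate | CC(=O)O[Si](C)(C)C
F16 | step 4 | 1,1-bis(trimethylsilyloxy)ethene | C=C(O[Si](C)(C)C)O[Si](C)(C)C
F17 | step 4 | methyl 5-methoxy-4-(3-methylbut-2-enyl)-3-oxo-8,8-bis(trimethylsilyloxy)-2-oxabicyclo[2.2.2]oct-5-ene-6-carboxylate (racemic) | COC(=O)C1=C(OC)C2(CC=C(C)C)C(=O)OC1CC2(O[Si](C)(C)C)O[Si](C)(C)C
F18 | step 4 | methyl 2-methoxy-3-(3-methylbut-2-enyl)-4,4-bis(trimethylsilyloxy)cyclohexa-1,5-diene-1-carboxylate | COC(=O)C1=CCC(O[Si](C)(C)C)(O[Si](C)(C)C)C(CC=C(C)C)=C1OC
F19 | step 4 | methyl 2-methoxy-3-(3-methylbut-2-enyl)-4-(trimethylsilyloxy)benzoate | COC(=O)c1ccc(O[Si](C)(C)C)c(CC=C(C)C)c1OC
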